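**Retrosynthetic overview**
1. Final events: the C10 silyl ether is removed. Before that, one Evans–Tishchenko/lactonisation step on a ring ketone (C6=O, C8–OH) places the tiglate on O8, sets C6 and closes the γ-lactone.
2. Key step, C3–C4 disconnection: Ni/Cr coupling of a (Z)-β-iodoenone with the C3 aldehyde closes the ten-membered carbocycle. The new C3 alkoxide adds across the ring to the C6 ketone, so the carbocycle and a 3,6-oxa bridge form in the same operation.
3. C7–C8 disconnection: a reagent-controlled syn boron aldol joins fragment A (C4–C7, C11–C13, C15) to fragment B (C1–C3, C8–C10, C14). A prenyl end masks the C3 aldehyde.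
4. Fragment A comes from but-2-yn-1-ol and methyl 2-(bromomethyl)acrylate; its Z-iodoalkene becomes the 4Z ring alkene. Fragment B comes from geraniol by Sharpless epoxidation, which sets C10.
5. Ring order: carbocycle and oxa bridge together, then the oxa bridge is exchanged for the γ-lactone.

Numbering and assumption: atom labels follow germacrane numbering of the target (ring C1–C10, lactone O on C6, C12 carbonyl, C13 methylidene, C14 methyl on C10, C15 methyl on C4). The (−)-Ipc2BOTf antipode (from (+)-α-pinene) is assumed to be the one whose Z-enolate attacks the Si face of the fragment B aldehyde; if the sense is the reverse, the (+)-reagent is used.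

**Step 1**
Reactants: 1 but-2-yn-1-ol
Product: 3 (Z)-3-iodobut-2-en-1-ol, via cyclic sodium vinylalanate 2 (not isolated)
Conditions: NaAlH2(OCH2CH2OMe)2, THF, 0 °C to rt; then I2, THF, −78 to 0 °C
Reagents that add atoms: iodine, [I][I]
Why: Hydroxyl-directed trans-hydroalumination gives the five-membered vinylalanate, and iodine cleaves its C–Al bond with retention, so iodine ends cis to the CH2OH group (Z), the geometry of the later ring alkene.

**Step 2**
Reactants: 3 (Z)-3-iodobut-2-en-1-ol
Product: 4 (Z)-3-iodobut-2-enal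
Conditions: MnO2, CH2Cl2, rt, dark
Reagents that add atoms: none
Why: Allylic alcohol oxidation with activated MnO2 is neutral, stops at the enal and does not scramble the Z-iodoalkene.

**Step 3**
Reactants: 4 (Z)-3-iodobut-2-enal; 5 methyl 2-(bromomethyl)acrylate
Product: 7 methyl (Z)-4-hydroxy-6-iodo-2-methylidenehept-5-enoate (racemic carbinol), via allylzinc bromide 6 (not isolated)
Conditions: Zn dust, THF/sat. aq. NH4Cl, 0 °C
Reagents that add atoms: none
Why: In this aqueous Barbier allylation zinc inserts only into the allylic C–Br bond and the ester-bearing allylzinc adds 1,2 to the enal, while the cold neutral medium keeps the hydroxy ester open; the racemic carbinol centre is erased in step 4.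

**Step 4**
Reactants: 7 methyl (Z)-4-hydroxy-6-iodo-2-methylidenehept-5-enoate
Product: 8 methyl (Z)-6-iodo-2-methylidene-4-oxohept-5-enoate (fragment A)
Conditions: MnO2, CH2Cl2, rt
Reagents that add atoms: none
Why: Neutral MnO2 oxidation of the secondary allylic alcohol gives the β-iodoenone without moving the 2-methylidene double bond into conjugation and without Z/E isomerisation.

**Step 5**
Reactants: 9 geraniol
Product: 10 (2S,3S)-2,3-epoxygeraniol
Conditions: Ti(OiPr)4 (5 mol %), L-(+)-diethyl tartrate (7 mol %), t-BuOOH, 4 Å sieves, CH2Cl2, −20 °C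
Reagents that add atoms: tert-butyl hydroperoxide, CC(C)(C)OO
Why: In the Sharpless asymmetric epoxidation the L-(+)-tartrate titanium complex delivers oxygen to one face of the allylic alkene only, giving the 2S,3S epoxide that fixes the future C10 and leaving the remote trisubstituted alkene untouched.

**Step 6**
Reactants: 10 (2S,3S)-2,3-epoxygeraniol
Product: 11 (S)-3,7-dimethyloct-6-ene-1,3-diol
Conditions: NaAlH2(OCH2CH2OMe)2, THF, 0 °C to rt
Reagents that add atoms: none
Why: In this directed reductive epoxide opening the alkoxyaluminate delivers hydride intramolecularly to C2, so the 1,3-diol forms and the tertiary C–O bond keeps its configuration.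

**Step 7**
Reactants: 11 (S)-3,7-dimethyloct-6-ene-1,3-diol
Product: 12 (S)-3,7-dimethyl-1,3-bis(triethylsilyloxy)oct-6-ene
Conditions: Et3SiOTf (2.5 equiv), 2,6-lutidine, CH2Cl2, 0 °C
Reagents that add atoms: triethylsilyl trifluoromethanesulfonate, CC[Si](CC)(CC)OS(=O)(=O)C(F)(F)F
Why: The silyl triflate is reactive enough to cap the tertiary as well as the primary hydroxyl, which blocks retro-aldol, dehydration and lactol formation later on.

**Step 8**
Reactants: 12 (S)-3,7-dimethyl-1,3-bis(triethylsilyloxy)oct-6-ene
Product: 13 (S)-3,7-dimethyl-3-(triethylsilyloxy)oct-6-enal (fragment B)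
Conditions: (COCl)2, DMSO, CH2Cl2, −78 to −40 °C; Et3N, −78 °C to rt
Reagents that add atoms: none
Why: Swern oxidation acts directly on a primary triethylsilyl ether because activated DMSO attacks only the unhindered silyl ether oxygen, which becomes the aldehyde oxygen while the tertiary silyl ether stays.

**Step 9**
Reactants: 8 methyl (Z)-6-iodo-2-methylidene-4-oxohept-5-enoate; 13 (S)-3,7-dimethyl-3-(triethylsilyloxy)oct-6-enal
Product: 16 acyclic syn-aldol adduct (7S,8R,10S), via boron enolate 14 (not isolated), via boron aldolate 15 (not isolated)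
Conditions: 8, (−)-Ipc2BOTf, i-Pr2NEt, CH2Cl2, −78 °C; 13, −78 to −20 °C; H2O2, MeOH, pH 7 buffer, 0 °C
Reagents that add atoms: none
Why: In this Paterson-type boron aldol the ketone can enolise only toward C7 and gives the Z-enolate, whose closed chair transition state gives the C7/C8 syn relationship at the α-carbon, while the isopinocampheyl ligands select the Si face of the aldehyde (8R).

**Step 10**
Reactants: 16 acyclic syn-aldol adduct (7S,8R,10S)
Product: 18 keto aldehyde (7S,8R,10S) with free C3 aldehyde, via ozonide 17 (not isolated)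
Conditions: O3 (1 equiv), CH2Cl2, −78 °C; Me2S, −78 °C to rt
Reagents that add atoms: ozone, [O-][O+]=O
Why: Ozonolysis is chemoselective because the electron-rich trisubstituted prenyl alkene reacts far faster than the electron-poor iodoenone and acrylate double bonds.

**Step 11**
Reactants: 18 keto aldehyde (7S,8R,10S)
Product: 20 oxa-bridged hemiketal (3S,6S,7S,8R,10S), via macrocyclic hydroxy enone 19 (not isolated)
Conditions: CrCl2 (10 equiv), NiCl2 (0.1 equiv), DMSO/THF, slow addition of 18 to 1 mM, rt
Reagents that add atoms: none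
Why: In this Nozaki–Hiyama–Kishi reaction zerovalent nickel inserts into the activated β-iodoenone C–I bond with retention of the Z geometry, the alkenylchromium tolerates the free aldol, ester and silyl ether and adds only to the aldehyde, the C3 alkoxide then closes onto the cis-disposed C6 ketone to give the 2,5-dihydrofuran hemiketal (dehydration to a six-atom-bridged furan is too strained), and C3 is expected to be S from attack on the outer aldehyde face of the folded chain in which chromium stays bound to the C6 carbonyl and the C7 branch and C10 silyloxy group point outward.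

**Step 12**
Reactants: 20 oxa-bridged hemiketal (3S,6S,7S,8R,10S); 21 (E)-2-methylbut-2-enal (tiglic aldehyde)
Product: 23 C10 triethylsilyl ether of the target (3S,6R,7S,8R,10S), via C6 carbinol ester 22 (not isolated)
Conditions: SmI2 (0.3 equiv), 21 (6 equiv), THF, −10 °C
Reagents that add atoms: none
Why: In this Evans–Tishchenko reduction the trivalent samarium alkoxide reopens the hemiketal, O8 forms the hemiacetal of 21 and passes its hydride to the C6 ketone through a chelated six-membered chair, which gives the 1,3-anti (6R) carbinol and leaves the oxidised aldehyde as the tiglate on O8 only, and the C6 alkoxide then lactonises onto the adjacent methyl ester to give the cis-fused α-methylidene-γ-lactone.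

**Step 13**
Reactants: 23 C10 triethylsilyl ether of the target
Product: 24 target CNP0137971.1 (3S,4Z,6R,7S,8R,10S)
Conditions: HF·pyridine, pyridine, THF, 0 °C to rt
Reagents that add atoms: none
Why: Buffered fluoride desilylation frees the tertiary C10 alcohol without touching the tiglate, the α-methylidene lactone or the allylic alcohol, and no stereocentre is involved.

**Compound list**
1 | but-2-yn-1-ol | CC#CCO | starting material
2 | cyclic sodium vinylalanate (five-membered O–Al–C chelate, two 2-methoxyethoxy groups on Al) | CC1=CCO[Al-]1(OCCOC)OCCOC.[Na+] | intermediate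
3 | (Z)-3-iodobut-2-en-1-ol | OC/C=C(/C)I | intermediate
4 | (Z)-3-iodobut-2-enal | O=C/C=C(/C)I | intermediate
5 | methyl 2-(bromomethyl)acrylate | C=C(CBr)C(=O)OC | starting material
6 | [2-(methoxycarbonyl)allyl]zinc bromide | C=C(C[Zn]Br)C(=O)OC | intermediate
7 | methyl (Z)-4-hydroxy-6-iodo-2-methylidenehept-5-enoate, racemic carbinol | C=C(CC(O)/C=C(/C)I)C(=O)OC | intermediate
8 | methyl (Z)-6-iodo-2-methylidene-4-oxohept-5-enoate, fragment A | C=C(CC(=O)/C=C(/C)I)C(=O)OC | intermediate
9 | geraniol | CC(C)=CCC/C(C)=C/CO | starting material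
10 | (2S,3S)-2,3-epoxygeraniol | CC(C)=CCC[C@]1(C)O[C@H]1CO | intermediate
11 | (S)-3,7-dimethyloct-6-ene-1,3-diol | CC(C)=CCC[C@](C)(O)CCO | intermediate
12 | (S)-3,7-dimethyl-1,3-bis(triethylsilyloxy)oct-6-ene | CC(C)=CCC[C@](C)(O[Si](CC)(CC)CC)CCO[Si](CC)(CC)CC | intermediate
13 | (S)-3,7-dimethyl-3-(triethylsilyloxy)oct-6-enal, fragment B | CC(C)=CCC[C@](C)(O[Si](CC)(CC)CC)CC=O | intermediate
14 | (Z)-diisopinocampheylboron enolate of 8 | C=C(C(=O)OC)/C=C(/C=C(/C)I)OB([C@@H]1C[C@@H]2C[C@H]([C@H]1C)C2(C)C)[C@@H]1C[C@@H]2C[C@H]([C@H]1C)C2(C)C | intermediate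
15 | O8-diisopinocampheylboron aldolate of 16 | CC(C)=CCC[C@](C)(O[Si](CC)(CC)CC)C[C@@H](OB([C@@H]1C[C@@H]2C[C@H]([C@H]1C)C2(C)C)[C@@H]1C[C@@H]2C[C@H]([C@H]1C)C2(C)C)[C@H](C(=C)C(=O)OC)C(=O)/C=C(/C)I | intermediate
16 | acyclic syn-aldol adduct: C6 (Z)-β-iodoenone, C7 (S) bearing the 2-(methoxycarbonyl)vinylidene unit, C8 (R) OH, C10 (S) OSiEt3, prenyl terminus | CC(C)=CCC[C@](C)(O[Si](CC)(CC)CC)C[C@@H](O)[C@H](C(=C)C(=O)OC)C(=O)/C=C(/C)I | intermediate
17 | 1,2,4-trioxolane (ozonide) of the prenyl alkene of 16 | CC1(C)OOC(CC[C@](C)(O[Si](CC)(CC)CC)C[C@@H](O)[C@H](C(=C)C(=O)OC)C(=O)/C=C(/C)I)O1 | intermediate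
18 | keto aldehyde: 16 with the prenyl alkene cut to the C3 aldehyde | O=CCC[C@](C)(O[Si](CC)(CC)CC)C[C@@H](O)[C@H](C(=C)C(=O)OC)C(=O)/C=C(/C)I | intermediate
19 | ten-membered (4Z)-3-hydroxy-6-oxo carbocycle (3S,7S,8R,10S), open form of 20 | COC(=O)C(=C)[C@@H]1C(=O)/C=C(/C)[C@@H](O)CC[C@](C)(O[Si](CC)(CC)CC)C[C@H]1O | intermediate
20 | 3,6-oxa-bridged hemiketal (2,5-dihydrofuran across the ten-membered ring; 3S,6S,7S,8R,10S) | COC(=O)C(=C)[C@@H]1[C@]2(O)C=C(C)[C@@H](O2)CC[C@](C)(O[Si](CC)(CC)CC)C[C@H]1O | intermediate
21 | (E)-2-methylbut-2-enal (tiglic aldehyde) | O=C/C(C)=C/C | starting material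
22 | ring 6R-carbinol methyl ester with O8 tiglate (3S,6R,7R,8R,10S) | COC(=O)C(=C)[C@@H]1[C@H](O)/C=C(/C)[C@@H](O)CC[C@](C)(O[Si](CC)(CC)CC)C[C@H]1OC(=O)/C(C)=C/C | intermediate
23 | C10 triethylsilyl ether of the target | C=C1C(=O)O[C@@H]2/C=C(/C)[C@@H](O)CC[C@](C)(O[Si](CC)(CC)CC)C[C@@H](OC(=O)/C(C)=C/C)[C@H]12 | intermediate
24 | CNP0137971.1, (3S,4Z,6R,7S,8R,10S)-3,10-dihydroxy-8-tigloyloxygermacra-4,11(13)-dien-12,6-olide | C=C1C(=O)O[C@@H]2/C=C(/C)[C@@H](O)CC[C@](C)(O)C[C@@H](OC(=O)/C(C)=C/C)[C@H]12 | target

**Totals**
Total step count: 13. Longest linear sequence: 9 (steps 5–13 from geraniol).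

**Steps most likely to fail**

Step 11 (ring-closure yield and the C3 configuration). The fallback removes C3 from the ring-closing event and sets it by reagent control. It starts from 20, used as whatever C3 mixture the coupling gives. Dess–Martin periodinane drains the hemiketal through its open form to the macrocyclic (Z)-ene-dione F1. SmI2 and 21 then reduce only the C6 ketone that is β to the C8 hydroxyl, and lactonisation gives the 3-oxo lactone tiglate F2. (R)-2-Methyl-CBS-oxazaborolidine with catecholborane at −78 °C reduces the C3 enone to the 3S alcohol. The route is rejoined at 23.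

Step 12 (the hemiketal may hide the ketone too well, or the strained ring aldol may undergo retro-aldol cleavage). The fallback builds the lactone before the carbocycle. It starts from 16. SmI2 and 21 on the acyclic aldol give the iodoalkenyl lactone tiglate F3. Ozonolysis of its prenyl alkene gives the lactone aldehyde F4. CrCl2/NiCl2 at high dilution closes C3–C4. The route is rejoined at 23.

Step 9 (facial control by the boron ligands and integrity of the cross-conjugated enolate). The fallback uses an open-transition-state Mukaiyama aldol under a chiral Lewis acid. It starts from 8. Me3SiOTf/Et3N gives the (Z)-trimethylsilyl dienol ether F5. This adds to 13 under a stoichiometric N-tosylvaline-derived oxazaborolidinone of the hand that opens the Si face, and dilute acid work-up removes the silyl group. The route is rejoined at 16.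

**Further compounds**
F1 | step 11 | macrocyclic (4Z)-3,6-dioxo carbocycle with C8 hydroxyl (7S,8R,10S) | COC(=O)C(=C)[C@@H]1C(=O)/C=C(/C)C(=O)CC[C@](C)(O[Si](CC)(CC)CC)C[C@H]1O
F2 | step 11 | 3-oxo analogue of 23 | C=C1C(=O)O[C@@H]2/C=C(/C)C(=O)CC[C@](C)(O[Si](CC)(CC)CC)C[C@@H](OC(=O)/C(C)=C/C)[C@H]12
F3 | step 12 | acyclic cis-lactone with (Z)-2-iodopropenyl group on C6, O8 tiglate, C10 OSiEt3 and prenyl terminus | C=C1C(=O)O[C@H](/C=C(/C)I)[C@@H]1[C@H](OC(=O)/C(C)=C/C)C[C@@](C)(O[Si](CC)(CC)CC)CCC=C(C)C
F4 | step 12 | C3 aldehyde from F3 | C=C1C(=O)O[C@H](/C=C(/C)I)[C@@H]1[C@H](OC(=O)/C(C)=C/C)C[C@@](C)(O[Si](CC)(CC)CC)CCC=O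
F5 | step 9 | (Z)-trimethylsilyl dienol ether of 8 | C=C(C(=O)OC)/C=C(/C=C(/C)I)O[Si](C)(C)C
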